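**Retrosynthetic overview**

- Target: (1R,2R,5S,6R)-2,6-bis(3,4-dimethoxyphenyl)-3,7-dioxabicyclo[3.3.0]octan-1-ol. Locants used below: ring A = C1(OH)–C2(Ar)–O3–C4–C5(H); ring B = C5–C6(Ar)–O7–C8–C1.
- Key disconnection: C5–C6 of ring B, made last by a strain-releasing anionic isomerization. The C6 benzylic carbanion of a 3,4-dimethoxybenzyl ether on O7 opens a C1–C5 epoxide fused to ring A; the precursor 14 is an isomer of the target and carries no protecting group.
- Enabling feature: the tertiary C1–OH cis to H5 at the ring fusion is the retron of an anti epoxide opening. C1 is fully substituted, so only C5 can be attacked. The C8–O7–CH2Ar arm on C1 lies anti to the epoxide oxygen, which puts the backside of C5 within reach. C6–H is benzylic and α to O7.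
- Epoxide 14 from 2,5-dihydrofuran 13 (epoxidation anti to the C2 aryl group); 13 by ring-closing metathesis of allyl ether 12; 12 from (R)-allylic alcohol 9 (Sharpless kinetic resolution); 9 from 3,4-dimethoxybenzaldehyde and a 2-lithioallyl 3,4-dimethoxybenzyl ether.
- Ring order: ring A (step 5), the temporary epoxide ring (step 6), ring B (step 7).

Key step: step 7

**Route**

Step 1
Reactants: 1 (3,4-dimethoxyphenyl)methanol; 2 2,3-dibromoprop-1-ene
Product: 4 4-{[(2-bromoprop-2-en-1-yl)oxy]methyl}-1,2-dimethoxybenzene, via sodium (3,4-dimethoxyphenyl)methanolate 3 (not isolated)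
Conditions: NaH, THF, 0 °C; then 2, Bu4NI (cat.), 0 °C to rt
Reagents that add atoms: none
Why: Williamson ether synthesis in which the sodium alkoxide displaces the allylic bromide of 2 by SN2 while the vinylic bromide stays inert; no stereocenter is formed.

Step 2
Reactants: 4 4-{[(2-bromoprop-2-en-1-yl)oxy]methyl}-1,2-dimethoxybenzene; 5 3,4-dimethoxybenzaldehyde
Product: 8 rac-1-(3,4-dimethoxyphenyl)-2-{[(3,4-dimethoxyphenyl)methoxy]methyl}prop-2-en-1-ol, via alkenyllithium 6 (not isolated), via lithium alkoxide 7 (not isolated)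
Conditions: tBuLi (2 equiv), Et2O, −78 °C; then 5, −78 °C; then H2O
Reagents that add atoms: none
Why: Bromine–lithium exchange at the vinylic bromide followed by 1,2-addition of the alkenyllithium to the aldehyde builds the carbinol carbon (the later C2) as a racemate, the alkoxymethyl group surviving because β-elimination of the ether is slow at −78 °C.

Step 3
Reactants: 8 rac-1-(3,4-dimethoxyphenyl)-2-{[(3,4-dimethoxyphenyl)methoxy]methyl}prop-2-en-1-ol
Product: 9 (1R)-1-(3,4-dimethoxyphenyl)-2-{[(3,4-dimethoxyphenyl)methoxy]methyl}prop-2-en-1-ol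
Conditions: Ti(OiPr)4 (cat.), L-(+)-diisopropyl tartrate (cat.), tBuOOH (0.6 equiv), 4 Å MS, CH2Cl2, −20 °C; stopped just past half conversion
Reagents that add atoms: none
Why: Sharpless kinetic resolution (titanium tartrate-catalysed epoxidation of a secondary allylic alcohol): with L-(+)-diisopropyl tartrate the (S)-enantiomer should be epoxidized much faster, so the recovered alcohol is the (R)-enantiomer that carries the C2 configuration of the target.

Step 4
Reactants: 9 (1R)-1-(3,4-dimethoxyphenyl)-2-{[(3,4-dimethoxyphenyl)methoxy]methyl}prop-2-en-1-ol; 10 3-bromoprop-1-ene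
Product: 12 4-[(1R)-2-{[(3,4-dimethoxyphenyl)methoxy]methyl}-1-(prop-2-en-1-yloxy)prop-2-en-1-yl]-1,2-dimethoxybenzene, via sodium alkoxide 11 (not isolated)
Conditions: NaH, THF/DMF, 0 °C; then 10, Bu4NI (cat.), 0 °C to rt
Reagents that add atoms: none
Why: Williamson O-allylation of the secondary alkoxide with a primary allylic bromide (SN2 at the bromide), which does not touch the C–O bond of the stereocenter.

Step 5
Reactants: 12 4-[(1R)-2-{[(3,4-dimethoxyphenyl)methoxy]methyl}-1-(prop-2-en-1-yloxy)prop-2-en-1-yl]-1,2-dimethoxybenzene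
Product: 13 (2R)-2-(3,4-dimethoxyphenyl)-3-{[(3,4-dimethoxyphenyl)methoxy]methyl}-2,5-dihydrofuran
Conditions: second-generation Grubbs catalyst RuCl2(=CHPh)(H2IMes)(PCy3) (5 mol %), CH2Cl2, 40 °C
Reagents that add atoms: none
Why: Ring-closing olefin metathesis between the allyl ether and the 1,1-disubstituted alkene closes ring A as the 2,5-dihydrofuran (C1=C5) with loss of ethene and leaves C2 untouched.

Step 6
Reactants: 13 (2R)-2-(3,4-dimethoxyphenyl)-3-{[(3,4-dimethoxyphenyl)methoxy]methyl}-2,5-dihydrofuran
Product: 14 (1R,2R,5S)-2-(3,4-dimethoxyphenyl)-1-{[(3,4-dimethoxyphenyl)methoxy]methyl}-3,6-dioxabicyclo[3.1.0]hexane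
Conditions: mCPBA, CH2Cl2, 0 °C to rt
Reagents that add atoms: 3-chloroperoxybenzoic acid (mCPBA), OOC(=O)c1cccc(Cl)c1
Why: Prilezhaev epoxidation of the trisubstituted C1=C5 double bond, in which the peracid should approach the nearly flat dihydrofuran from the face opposite the C2 aryl group and thereby set C1 and C5 together (epoxide oxygen trans to the aryl group).

Step 7
Reactants: 14 (1R,2R,5S)-2-(3,4-dimethoxyphenyl)-1-{[(3,4-dimethoxyphenyl)methoxy]methyl}-3,6-dioxabicyclo[3.1.0]hexane
Product: 17 (1R,2R,5S,6R)-2,6-bis(3,4-dimethoxyphenyl)-3,7-dioxabicyclo[3.3.0]octan-1-ol, via potassium benzylic carbanion 15 (not isolated), via potassium alkoxide 16 (not isolated)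
Conditions: LiN(iPr)2/KOtBu (1:1), THF, −78 to −50 °C; then H2O
Reagents that add atoms: none
Why: Proposed new method: the mixed lithium amide/potassium alkoxide base removes one C6–H of the dimethoxybenzyl ether (benzylic and α to O7), and the carbanion attacks C5 from the face opposite the epoxide oxygen, an intramolecular SN2 opening driven by release of the epoxide strain that leaves the oxygen on C1 as the tertiary alkoxide; the closest known reaction type is the superbase-promoted cyclization of benzyl oxiranylmethyl ethers, which normally closes a four-membered ring at the proximal epoxide carbon. Ring B (C5–C6–O7–C8–C1) closes in the 5-endo-tet mode (the epoxide C1–C5 bond ends inside the new ring), which should be feasible here because the tether leaves C1 on the face anti to the epoxide oxygen and because the 4-exo alternative would require substitution at the fully substituted C1. C1 keeps the configuration set by the epoxidation, C5 is inverted so that H5 ends cis to the C1 oxygen (cis ring fusion), and C6 is set in the transition state with its aryl group on the convex (exo) face, away from ring A and from the endo C2 aryl group. The selectivity needed is metalation at the C6 methylene instead of at C2–H or C4–H (either of which would open the epoxide by β-elimination) or on the arenes; the unhindered primary benzylic position, the shielding of the tertiary C2–H by the adjacent fully substituted C1, and the low tendency of amide superbases to metalate anisole rings are expected to secure it. Protonation of the alkoxide on aqueous work-up should give 17 directly.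

**Compound list**

1 | (3,4-dimethoxyphenyl)methanol | COc1ccc(CO)cc1OC | starting material
2 | 2,3-dibromoprop-1-ene | C=C(Br)CBr | starting material
3 | sodium (3,4-dimethoxyphenyl)methanolate | COc1ccc(C[O-])cc1OC.[Na+] | intermediate
4 | 4-{[(2-bromoprop-2-en-1-yl)oxy]methyl}-1,2-dimethoxybenzene | C=C(Br)COCc1ccc(OC)c(OC)c1 | intermediate
5 | 3,4-dimethoxybenzaldehyde | COc1ccc(C=O)cc1OC | starting material
6 | alkenyllithium: {3-[(3,4-dimethoxyphenyl)methoxy]prop-1-en-2-yl}lithium | [Li]C(=C)COCc1ccc(OC)c(OC)c1 | intermediate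
7 | lithium alkoxide: lithium 1-(3,4-dimethoxyphenyl)-2-{[(3,4-dimethoxyphenyl)methoxy]methyl}prop-2-en-1-olate (racemic) | [Li+].[O-]C(c1ccc(OC)c(OC)c1)C(=C)COCc1ccc(OC)c(OC)c1 | intermediate
8 | rac-1-(3,4-dimethoxyphenyl)-2-{[(3,4-dimethoxyphenyl)methoxy]methyl}prop-2-en-1-ol | OC(c1ccc(OC)c(OC)c1)C(=C)COCc1ccc(OC)c(OC)c1 | intermediate
9 | (1R)-1-(3,4-dimethoxyphenyl)-2-{[(3,4-dimethoxyphenyl)methoxy]methyl}prop-2-en-1-ol | O[C@H](c1ccc(OC)c(OC)c1)C(=C)COCc1ccc(OC)c(OC)c1 | intermediate
10 | 3-bromoprop-1-ene | C=CCBr | starting material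
11 | sodium alkoxide: sodium (1R)-1-(3,4-dimethoxyphenyl)-2-{[(3,4-dimethoxyphenyl)methoxy]methyl}prop-2-en-1-olate | [Na+].[O-][C@H](c1ccc(OC)c(OC)c1)C(=C)COCc1ccc(OC)c(OC)c1 | intermediate
12 | 4-[(1R)-2-{[(3,4-dimethoxyphenyl)methoxy]methyl}-1-(prop-2-en-1-yloxy)prop-2-en-1-yl]-1,2-dimethoxybenzene | C=CCO[C@H](c1ccc(OC)c(OC)c1)C(=C)COCc1ccc(OC)c(OC)c1 | intermediate
13 | (2R)-2-(3,4-dimethoxyphenyl)-3-{[(3,4-dimethoxyphenyl)methoxy]methyl}-2,5-dihydrofuran | O1CC=C(COCc2ccc(OC)c(OC)c2)[C@H]1c1ccc(OC)c(OC)c1 | intermediate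
14 | (1R,2R,5S)-2-(3,4-dimethoxyphenyl)-1-{[(3,4-dimethoxyphenyl)methoxy]methyl}-3,6-dioxabicyclo[3.1.0]hexane | C1O[C@H](c2ccc(OC)c(OC)c2)[C@@]3(COCc2ccc(OC)c(OC)c2)O[C@@H]13 | intermediate
15 | potassium benzylic carbanion: potassium (3,4-dimethoxyphenyl)({[(1R,2R,5S)-2-(3,4-dimethoxyphenyl)-3,6-dioxabicyclo[3.1.0]hexan-1-yl]methoxy})methanide | C1O[C@H](c2ccc(OC)c(OC)c2)[C@@]3(CO[CH-]c2ccc(OC)c(OC)c2)O[C@@H]13.[K+] | intermediate
16 | potassium alkoxide: potassium (1R,2R,5S,6R)-2,6-bis(3,4-dimethoxyphenyl)-3,7-dioxabicyclo[3.3.0]octan-1-olate | COc1ccc([C@H]2OC[C@H]3[C@H](c4ccc(OC)c(OC)c4)OC[C@@]23[O-])cc1OC.[K+] | intermediate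
17 | (1R,2R,5S,6R)-2,6-bis(3,4-dimethoxyphenyl)-3,7-dioxabicyclo[3.3.0]octan-1-ol | COc1ccc([C@H]2OC[C@H]3[C@H](c4ccc(OC)c(OC)c4)OC[C@@]23O)cc1OC | target

**Step count and risks**

Total step count: 7. Longest linear sequence: 7 steps (1 and 2 to 17).

The three steps most likely to fail, riskiest first:

(a) The key step, step 7 (proposed new method). The base may remove C2–H or a C4–H instead of a C6–H and open the epoxide by β-elimination, the benzylic carbanion may undergo a 1,2-Wittig shift, or the 5-endo trajectory may be too slow. The fallback uses known reactions and reverses the polarity (C6 as an oxocarbenium carbon, C5 as an enol ether carbon); it sets out from 14 and returns at 17. Opening of the epoxide at C5 with PhSeNa ((PhSe)2, NaBH4, EtOH) should give the hydroxy selenide (2R,3R,4R)-2-(3,4-dimethoxyphenyl)-3-{[(3,4-dimethoxyphenyl)methoxy]methyl}-4-(phenylselanyl)oxolan-3-ol F1. Oxidation with H2O2/pyridine and syn-elimination of the selenoxide toward C4, the only carbon that carries β-hydrogens, should give the cyclic enol ether (2R,3R)-2-(3,4-dimethoxyphenyl)-3-{[(3,4-dimethoxyphenyl)methoxy]methyl}-2,3-dihydrofuran-3-ol F2. DDQ with 4 Å MS in CH2Cl2 at 0 °C should oxidize the dimethoxybenzyl ether and let the tertiary hydroxyl capture the cation as the spiro arylidene acetal (5R,6R)-2,6-bis(3,4-dimethoxyphenyl)-1,3,7-trioxaspiro[4.4]non-8-ene F3 (epimers at the acetal carbon, which becomes trigonal again). BF3·OEt2 and Et3SiH in CH2Cl2 at −78 °C should then ionize the acetal toward the O7 oxocarbenium ion, which the enol ether carbon C5 attacks on the face of the C8 arm to close ring B; the resulting C4 oxocarbenium ion is reduced by the silane to give 17.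

(b) The resolution, step 3. The selectivity factor may be low, or the titanium Lewis acid may ionize the electron-rich benzylic allylic alcohol. The fallback sets out from 4 and 5 and returns at 9, bypassing 8. A catalytic enantioselective Nozaki–Hiyama–Kishi alkenylation (CrCl2 and NiCl2 as catalysts with a chiral sulfonamide ligand, Mn powder as reductant, Me3SiCl, THF/MeCN) should give the silyl ether {[(1R)-1-(3,4-dimethoxyphenyl)-2-{[(3,4-dimethoxyphenyl)methoxy]methyl}prop-2-en-1-yl]oxy}(trimethyl)silane F4, which K2CO3 in MeOH should cleave to 9.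

(c) The organolithium addition, step 2. The 2-lithioallyl ether may lose lithium alkoxide by β-elimination, or the base may metalate the benzylic ether. The fallback sets out from 5 and returns at 8. The dianion of commercially available 2-bromoprop-2-en-1-ol (tBuLi, Et2O, −78 °C), whose alkoxide cannot be eliminated, should add to 5 to give rac-1-(3,4-dimethoxyphenyl)-2-methylidenepropane-1,3-diol F5. Tin-mediated selective alkylation of the primary hydroxyl (Bu2SnO, toluene, reflux; then 4-(bromomethyl)-1,2-dimethoxybenzene, CsF, DMF) should give 8.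

Further compounds
F1 | step 7 | (2R,3R,4R)-2-(3,4-dimethoxyphenyl)-3-{[(3,4-dimethoxyphenyl)methoxy]methyl}-4-(phenylselanyl)oxolan-3-ol | C1O[C@H](c2ccc(OC)c(OC)c2)[C@](O)(COCc2ccc(OC)c(OC)c2)[C@@H]1[Se]c1ccccc1
F2 | step 7 | (2R,3R)-2-(3,4-dimethoxyphenyl)-3-{[(3,4-dimethoxyphenyl)methoxy]methyl}-2,3-dihydrofuran-3-ol | O1C=C[C@@](O)(COCc2ccc(OC)c(OC)c2)[C@H]1c1ccc(OC)c(OC)c1
F3 | step 7 | (5R,6R)-2,6-bis(3,4-dimethoxyphenyl)-1,3,7-trioxaspiro[4.4]non-8-ene | O1C=C[C@@]2(COC(c3ccc(OC)c(OC)c3)O2)[C@H]1c1ccc(OC)c(OC)c1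
F4 | step 3 | {[(1R)-1-(3,4-dimethoxyphenyl)-2-{[(3,4-dimethoxyphenyl)methoxy]methyl}prop-2-en-1-yl]oxy}(trimethyl)silane | C[Si](C)(C)O[C@H](c1ccc(OC)c(OC)c1)C(=C)COCc1ccc(OC)c(OC)c1
F5 | step 2 | rac-1-(3,4-dimethoxyphenyl)-2-methylidenepropane-1,3-diol | OCC(=C)C(O)c1ccc(OC)c(OC)c1
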